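**Assumption:** CNP0283603.1 is taken exactly as the SMILES given: the 6‑O‑[(E)‑3‑hydroxycinnamoyl] ester of eudesmane‑4β,6β‑diol, (4S,5S,6R,7S,10R), a trans‑decalin with 10β‑CH3, 5α‑H, axial 4β‑OH, axial 6β‑O and equatorial 7β‑isopropyl. Eudesmane numbering is used for the decalin. Step 1 is assumed to give roughly 85–90% ee, and the diol 13 is assumed crystalline so that it can be recrystallised to enantiopurity.

**Retrosynthetic overview**
1. C6–O ester bond: target ⇒ eudesmane‑4β,6β‑diol + O‑silylated m‑coumaroyl chloride (separate branch from 3‑hydroxybenzaldehyde and malonic acid).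
2. 6β‑OH ⇒ 4β‑hydroxyeudesman‑6‑one by α‑face hydride delivery.
3. C4–C5 bond ⇒ intramolecular aldol addition of a 2‑isopropyl‑5‑methyl‑5‑(4‑oxopentyl)cyclohexanone; C4, C5 and C7 are set thermodynamically from C10.
4. Isopropyl ⇒ acetone aldol, dehydration, hydrogenation; quaternary C10 ⇒ copper‑catalysed asymmetric conjugate addition of a ketal‑masked 4‑oxopentyl Grignard to 3‑methylcyclohexenone.
5. Ring order: ring B is the purchased cyclohexenone; ring A is closed last by the aldol.

**Route**

Step 1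
Reactants: 1 3-methylcyclohex-2-en-1-one; 2 2-(3-chloropropyl)-2-methyl-1,3-dioxolane
Product: 4 (S)-3-methyl-3-[3-(2-methyl-1,3-dioxolan-2-yl)propyl]cyclohexan-1-one, via Grignard reagent 3 (not isolated)
Conditions: 2, Mg (I2-activated), Et2O, reflux; then 1, Cu(OTf)2 (3 mol%), chiral C2-symmetric 4,5-diphenylimidazolinium salt (NHC precursor, 4 mol%), Et2O, 0 °C; aq. NH4Cl
Reagents that add atoms: none
Why: Copper-catalysed asymmetric conjugate addition of the alkyl Grignard to the β,β-disubstituted enone gives the 1,4-adduct, the chiral carbene ligand (enantiomer chosen accordingly) selecting the enone face so that the quaternary carbon (future C10) is formed as S.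

Step 2
Reactants: 4 (S)-3-methyl-3-[3-(2-methyl-1,3-dioxolan-2-yl)propyl]cyclohexan-1-one; 5 acetone
Product: 7 (5R)-2-(2-hydroxypropan-2-yl)-5-methyl-5-[3-(2-methyl-1,3-dioxolan-2-yl)propyl]cyclohexan-1-one (C2 epimer mixture), via lithium enolate 6 (not isolated)
Conditions: LiN(i-Pr)2, THF, −78 °C; acetone, −78 °C; AcOH quench at −78 °C
Reagents that add atoms: none
Why: Kinetic deprotonation by the bulky amide occurs at the CH2 remote from the quaternary carbon and the lithium enolate undergoes a directed aldol addition to acetone; the new CH centre is epimerisable and is fixed only in step 5 (the R descriptor of the quaternary carbon is a CIP change, not an inversion).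

Step 3
Reactants: 7 (5R)-2-(2-hydroxypropan-2-yl)-5-methyl-5-[3-(2-methyl-1,3-dioxolan-2-yl)propyl]cyclohexan-1-one
Product: 9 (5R)-5-methyl-5-[3-(2-methyl-1,3-dioxolan-2-yl)propyl]-2-(propan-2-ylidene)cyclohexan-1-one, via tertiary mesylate 8 (not isolated)
Conditions: MsCl, Et3N, DMAP (cat.), CH2Cl2, 0 °C; then DBU, rt
Reagents that add atoms: none
Why: Mesylation of the tertiary carbinol followed by base-induced E1cB elimination of the β-mesyloxy ketone gives only the conjugated isopropylidene ketone under non-aqueous conditions that leave the ketal intact; no stereocentre is involved.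

Step 4
Reactants: 9 (5R)-5-methyl-5-[3-(2-methyl-1,3-dioxolan-2-yl)propyl]-2-(propan-2-ylidene)cyclohexan-1-one
Product: 10 (5R)-5-methyl-5-[3-(2-methyl-1,3-dioxolan-2-yl)propyl]-2-(propan-2-yl)cyclohexan-1-one (C2 epimer mixture)
Conditions: H2 (1 atm), Pd/C (palladium on carbon, 10 wt%), EtOAc, rt
Reagents that add atoms: none
Why: Heterogeneous catalytic hydrogenation saturates the conjugated exocyclic alkene while ketone and ketal survive; the α-centre forms as a mixture that is equilibrated in step 5.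

Step 5
Reactants: 10 (5R)-5-methyl-5-[3-(2-methyl-1,3-dioxolan-2-yl)propyl]-2-(propan-2-yl)cyclohexan-1-one
Product: 12 (2S,4aR,8S,8aR)-8-hydroxy-4a,8-dimethyl-2-(propan-2-yl)octahydronaphthalen-1(2H)-one (4β-hydroxyeudesman-6-one), via diketone 11 (not isolated)
Conditions: 1 M aq. HCl (cat.), THF, rt; then same flask, MeOH, aq. KOH to pH 13–14, 0.02 M, 0 °C → rt; AcOH quench as soon as enone appears
Reagents that add atoms: water O
Why: Ketal hydrolysis frees the methyl ketone and a reversible base-mediated intramolecular aldol addition (6-enolexo, ring enolate carbon C5 onto the C4 methyl ketone) closes ring A under thermodynamic control, which favours the trans ring fusion, the equatorial 7-isopropyl group (epimerised through the enolate) and the equatorial 4-CH3 with axial, hydrogen-bonded 4β-OH, because the C4 epimer would place CH3 1,3-diaxial to the angular methyl.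

Step 6
Reactants: 12 (2S,4aR,8S,8aR)-8-hydroxy-4a,8-dimethyl-2-(propan-2-yl)octahydronaphthalen-1(2H)-one
Product: 13 (1R,2S,4aR,8S,8aS)-4a,8-dimethyl-2-(propan-2-yl)decahydronaphthalene-1,8-diol (eudesmane-4β,6β-diol)
Conditions: NaBH4, MeOH, −20 → 0 °C; recrystallise
Reagents that add atoms: none
Why: Borohydride reduction of the cyclohexanone takes the equatorial trajectory from the α face because the β face is screened by the syn-axial angular CH3 and 4β-OH, giving the axial 6β-alcohol.

Step 7
Reactants: 14 3-hydroxybenzaldehyde; 15 malonic acid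
Product: 17 (E)-3-(3-hydroxyphenyl)prop-2-enoic acid, via 2-(3-hydroxybenzylidene)malonic acid 16 (not isolated)
Conditions: pyridine, piperidine (cat.), 90 °C; aq. HCl
Reagents that add atoms: none
Why: Knoevenagel–Doebner condensation followed by in situ decarboxylation gives the E-cinnamic acid.

Step 8
Reactants: 17 (E)-3-(3-hydroxyphenyl)prop-2-enoic acid
Product: 18 tert-butyldimethylsilyl (E)-3-[3-(tert-butyldimethylsilyloxy)phenyl]prop-2-enoate
Conditions: TBSCl (2.4 equiv), imidazole, DMF, rt
Reagents that add atoms: tert-butyldimethylsilyl chloride CC(C)(C)[Si](C)(C)Cl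
Why: Imidazole-promoted silylation caps both the phenol and the carboxylic acid.

Step 9
Reactants: 18 tert-butyldimethylsilyl (E)-3-[3-(tert-butyldimethylsilyloxy)phenyl]prop-2-enoate
Product: 19 (E)-3-[3-(tert-butyldimethylsilyloxy)phenyl]prop-2-enoic acid
Conditions: AcOH/THF/H2O 3:1:1, rt
Reagents that add atoms: none
Why: Selective solvolysis cleaves the very labile silyl ester while the aryl silyl ether survives mild aqueous acid.

Step 10
Reactants: 19 (E)-3-[3-(tert-butyldimethylsilyloxy)phenyl]prop-2-enoic acid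
Product: 20 (E)-3-[3-(tert-butyldimethylsilyloxy)phenyl]prop-2-enoyl chloride
Conditions: (COCl)2, DMF (cat.), CH2Cl2, 0 °C → rt; evaporate
Reagents that add atoms: oxalyl chloride ClC(=O)C(=O)Cl
Why: Vilsmeier-type activation converts the acid into the acid chloride without touching the alkene geometry or the silyl ether.

Step 11
Reactants: 13 (1R,2S,4aR,8S,8aS)-4a,8-dimethyl-2-(propan-2-yl)decahydronaphthalene-1,8-diol; 20 (E)-3-[3-(tert-butyldimethylsilyloxy)phenyl]prop-2-enoyl chloride
Product: 21 (1R,2S,4aR,8S,8aS)-8-hydroxy-4a,8-dimethyl-2-(propan-2-yl)decahydronaphthalen-1-yl (E)-3-[3-(tert-butyldimethylsilyloxy)phenyl]prop-2-enoate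
Conditions: DMAP, Et3N, CH2Cl2, 0 → 40 °C
Reagents that add atoms: none
Why: DMAP-catalysed acylation (nucleophilic catalysis through the acylpyridinium) esterifies the secondary 6β-OH while the tertiary 4-OH stays free; no stereocentre is touched.

Step 12
Reactants: 21 (1R,2S,4aR,8S,8aS)-8-hydroxy-4a,8-dimethyl-2-(propan-2-yl)decahydronaphthalen-1-yl (E)-3-[3-(tert-butyldimethylsilyloxy)phenyl]prop-2-enoate
Product: 22 (1R,2S,4aR,8S,8aS)-8-hydroxy-4a,8-dimethyl-2-(propan-2-yl)decahydronaphthalen-1-yl (2E)-3-(3-hydroxyphenyl)prop-2-enoate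
Conditions: Bu4NF, AcOH (1:1), THF, 0 °C
Reagents that add atoms: none
Why: Buffered fluoride desilylation cleaves the aryl silyl ether and leaves the cinnamate ester and tertiary alcohol intact.

**Compound list**
1 | 3-methylcyclohex-2-en-1-one | CC1=CC(=O)CCC1 | starting material
2 | 2-(3-chloropropyl)-2-methyl-1,3-dioxolane | CC1(CCCCl)OCCO1 | starting material
3 | [3-(2-methyl-1,3-dioxolan-2-yl)propyl]magnesium chloride | CC1(CCC[Mg]Cl)OCCO1 | intermediate
4 | (S)-3-methyl-3-[3-(2-methyl-1,3-dioxolan-2-yl)propyl]cyclohexan-1-one | O=C1CCC[C@@](C)(CCCC2(C)OCCO2)C1 | intermediate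
5 | acetone | CC(C)=O | starting material
6 | kinetic lithium enolate of 4 (enolate double bond away from the quaternary carbon) | [Li]OC1=CCC[C@@](C)(CCCC2(C)OCCO2)C1 | intermediate
7 | (5R)-2-(2-hydroxypropan-2-yl)-5-methyl-5-[3-(2-methyl-1,3-dioxolan-2-yl)propyl]cyclohexan-1-one (C2 epimer mixture) | CC(C)(O)C1CC[C@@](C)(CCCC2(C)OCCO2)CC1=O | intermediate
8 | tertiary methanesulfonate of 7 | CC(C)(OS(C)(=O)=O)C1CC[C@@](C)(CCCC2(C)OCCO2)CC1=O | intermediate
9 | (5R)-5-methyl-5-[3-(2-methyl-1,3-dioxolan-2-yl)propyl]-2-(propan-2-ylidene)cyclohexan-1-one | CC(C)=C1CC[C@@](C)(CCCC2(C)OCCO2)CC1=O | intermediate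
10 | (5R)-5-methyl-5-[3-(2-methyl-1,3-dioxolan-2-yl)propyl]-2-(propan-2-yl)cyclohexan-1-one (C2 epimer mixture) | CC(C)C1CC[C@@](C)(CCCC2(C)OCCO2)CC1=O | intermediate
11 | (5R)-5-methyl-5-(4-oxopentyl)-2-(propan-2-yl)cyclohexan-1-one (C2 epimer mixture) | CC(C)C1CC[C@@](C)(CCCC(C)=O)CC1=O | intermediate
12 | (2S,4aR,8S,8aR)-8-hydroxy-4a,8-dimethyl-2-(propan-2-yl)octahydronaphthalen-1(2H)-one (4β-hydroxyeudesman-6-one) | CC(C)[C@@H]1CC[C@@]2(C)CCC[C@](C)(O)[C@@H]2C1=O | intermediate
13 | (1R,2S,4aR,8S,8aS)-4a,8-dimethyl-2-(propan-2-yl)decahydronaphthalene-1,8-diol (eudesmane-4β,6β-diol) | CC(C)[C@@H]1CC[C@@]2(C)CCC[C@](C)(O)[C@@H]2[C@@H]1O | intermediate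
14 | 3-hydroxybenzaldehyde | O=Cc1cccc(O)c1 | starting material
15 | malonic acid | OC(=O)CC(O)=O | starting material
16 | 2-(3-hydroxybenzylidene)malonic acid | OC(=O)C(=Cc1cccc(O)c1)C(O)=O | intermediate
17 | (E)-3-(3-hydroxyphenyl)prop-2-enoic acid | OC(=O)/C=C/c1cccc(O)c1 | intermediate
18 | tert-butyldimethylsilyl (E)-3-[3-(tert-butyldimethylsilyloxy)phenyl]prop-2-enoate | CC(C)(C)[Si](C)(C)OC(=O)/C=C/c1cccc(O[Si](C)(C)C(C)(C)C)c1 | intermediate
19 | (E)-3-[3-(tert-butyldimethylsilyloxy)phenyl]prop-2-enoic acid | OC(=O)/C=C/c1cccc(O[Si](C)(C)C(C)(C)C)c1 | intermediate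
20 | (E)-3-[3-(tert-butyldimethylsilyloxy)phenyl]prop-2-enoyl chloride | ClC(=O)/C=C/c1cccc(O[Si](C)(C)C(C)(C)C)c1 | intermediate
21 | (1R,2S,4aR,8S,8aS)-8-hydroxy-4a,8-dimethyl-2-(propan-2-yl)decahydronaphthalen-1-yl (E)-3-[3-(tert-butyldimethylsilyloxy)phenyl]prop-2-enoate | CC(C)[C@@H]1CC[C@@]2(C)CCC[C@](C)(O)[C@@H]2[C@@H]1OC(=O)/C=C/c1cccc(O[Si](C)(C)C(C)(C)C)c1 | intermediate
22 | (1R,2S,4aR,8S,8aS)-8-hydroxy-4a,8-dimethyl-2-(propan-2-yl)decahydronaphthalen-1-yl (2E)-3-(3-hydroxyphenyl)prop-2-enoate | CC(C)[C@@H]1CC[C@@]2(C)CCC[C@](C)(O)[C@@H]2[C@@H]1OC(=O)/C=C/c1cccc(O)c1 | target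

**Totals**
Total step count: 12. Longest linear sequence: 8 (steps 1–6, 11, 12); the acid branch (steps 7–10) joins at step 11.

**Three steps most likely to fail**

Step 5 (aldol ring closure). The ketol may dehydrate to the enone, give the C4 epimer, or divert reversibly into a bridged ketol (chain enolate onto the ring ketone).

Step 1 (asymmetric conjugate addition). The ketal oxygen atoms of the Grignard reagent may erode enantioselectivity or reactivity. The fallback sets out from 2 and returns at 4, with the roles of the two β-substituents exchanged. Grignard reagent 3 (made in THF) adds 1,2 to 3-ethoxycyclohex-2-en-1-one, and cold dilute acid work-up (Stork–Danheiser transposition) gives 3-[3-(2-methyl-1,3-dioxolan-2-yl)propyl]cyclohex-2-en-1-one F1. Asymmetric conjugate methylation with Me3Al, copper thiophene-2-carboxylate (C5H3CuO2S, 2 mol%) and a chiral biphenol-derived phosphoramidite (4 mol%) in Et2O at −30 °C, with the ligand enantiomer chosen for the S product, then gives 4.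

Step 11 (acylation of the hindered axial 6β-OH). The alcohol is flanked by the isopropyl group and syn-axial to 4-OH and the angular methyl, so the bulky cinnamoyl chloride may react sluggishly. The fallback sets out from 13 and returns at 21, building the cinnamate on the alcohol. The small diethylphosphonoacetic acid is coupled with DCC and DMAP (cat.) in CH2Cl2 to give eudesmane-4β,6β-diol 6-O-(diethoxyphosphoryl)acetate F2. Separately, 14 is silylated (TBSCl, imidazole, DMF) to 3-(tert-butyldimethylsilyloxy)benzaldehyde F3. A Horner–Wadsworth–Emmons olefination of F2 with F3 under LiCl, DBU, MeCN gives the E-cinnamate 21 directly.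

**Further compounds**
F1 | step 1 | 3-[3-(2-methyl-1,3-dioxolan-2-yl)propyl]cyclohex-2-en-1-one | O=C1C=C(CCCC2(C)OCCO2)CCC1
F2 | step 11 | eudesmane-4β,6β-diol 6-O-(diethoxyphosphoryl)acetate | CC(C)[C@@H]1CC[C@@]2(C)CCC[C@](C)(O)[C@@H]2[C@@H]1OC(=O)CP(=O)(OCC)OCC
F3 | step 11 | 3-(tert-butyldimethylsilyloxy)benzaldehyde | O=Cc1cccc(O[Si](C)(C)C(C)(C)C)c1
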